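**Retrosynthetic overview** (chain numbering: C1 = lactone C=O, C5 = ring CH–O, C7/C9/C11 = carbinols, C12–C20 = nonyl)
1. Last events: cleave the C11 silyl ether; make C9–OH from a C9 ketone by 1,3-syn reduction directed by the free C7–OH. The ketone is stored as a 1,3-dithiane.
2. Dihydropyranone (the only ring of the target, closed after the whole C4–C20 chain exists): the C3–C4 bond comes from the dianion of 3-(phenylsulfonyl)propanoic acid, a β-acyl vinyl anion (homoenolate-type) equivalent, opening a C4–C5 terminal epoxide. Lactonisation and sulfinate loss follow.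
3. Key disconnection, C8–C9 and C9–C10 in one flask: a 2-silyl-1,3-dithiane acyl-anion linchpin opens (R)-1,2-epoxyundecane and, after 1,4-Brook relay, one end of C2-symmetric (2R,4R)-1,2:4,5-diepoxypentane. The bis-epoxide is desymmetrised and its second oxirane is kept for line 2.
4. Stereochemistry: C11 from the mono-epoxide, C5 and C7 (anti) from the bis-epoxide, C9 from the directed reduction (7,9-syn, hence 9,11-anti).
5. Building blocks: (R)-epichlorohydrin + n-C8H17MgBr gives the mono-epoxide; acetylacetone, via the 1,5-dichlorodiketone and RuCl2[(S)-BINAP]/H2, gives the bis-epoxide. Ring order: oxiranes first, dihydropyranone last (step 6); the dithiane is bought pre-formed.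

Assumption: operations run in one flask without isolating an intermediate are counted as one step.

**Step 1**
Reactants: 1 (R)-epichlorohydrin; 2 n-octylmagnesium bromide
Product: 4 (2R)-2-nonyloxirane, via bromomagnesium (2R)-1-chloroundecan-2-olate 3 (not isolated)
Conditions: 2 (1.1 equiv), CuI (5 mol%), THF, −40 → 0 °C; then 5 M aq. NaOH, rt; distil
Reagents that add atoms: none
Why: CuI-catalysed Grignard opening of the epoxide at its CH2 terminus followed by Williamson (intramolecular SN2) closure of the chlorohydrin onto CH2Cl; the stereocentre is never a reacting carbon, so the R configuration of 1 is carried into 4.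

**Step 2**
Reactants: 5 pentane-2,4-dione (acetylacetone); 6 chloroacetyl chloride
Product: 7 1,5-dichloropentane-2,4-dione
Conditions: 6 (2.5 equiv), AlCl3 (2.5 equiv), PhNO2, 60 °C; ice/HCl; distil
Reagents that add atoms: none
Why: AlCl3-mediated C-acylation of the diketone followed by retro-Claisen loss of acetyl chloride (acyl exchange), run twice, replaces both acetyl groups by chloroacetyl groups; no stereocentre is involved.

**Step 3**
Reactants: 7 1,5-dichloropentane-2,4-dione
Product: 8 (2R,4R)-1,5-dichloropentane-2,4-diol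
Conditions: H2 (80 atm), RuCl2[(S)-BINAP] (0.2 mol%), MeOH, 80 °C; recrystallise
Reagents that add atoms: none
Why: Noyori asymmetric hydrogenation of a β-diketone, in which the chelated substrate is reduced on the catalyst-controlled face at each carbonyl (the facial sense that gives (R)-4-chloro-3-hydroxybutanoate from 4-chloroacetoacetate), so the anti, C2-symmetric 2R,4R diol dominates and is made stereopure by recrystallisation.

**Step 4**
Reactants: 8 (2R,4R)-1,5-dichloropentane-2,4-diol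
Product: 9 (2R,4R)-1,2:4,5-diepoxypentane
Conditions: KOH (powdered, 4 equiv), Et2O, rt; distil
Reagents that add atoms: none
Why: double Williamson epoxide closure (intramolecular SN2 at the two CH2Cl carbons, which are not stereocentres), so both carbinol configurations are retained.

**Step 5 (key step)**
Reactants: 10 2-(tert-butyldimethylsilyl)-1,3-dithiane; 4 (2R)-2-nonyloxirane; 9 (2R,4R)-1,2:4,5-diepoxypentane
Product: 14 (2R)-1-{2-[(2R)-2-(tert-butyldimethylsilyloxy)undecyl]-1,3-dithian-2-yl}-3-[(2R)-oxiran-2-yl]propan-2-ol, via silyl dithianyllithium 11 (not isolated), via lithium alkoxide 12 (not isolated), via Brook-shifted dithianyllithium 13 (not isolated)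
Conditions: t-BuLi (1.05 equiv), Et2O, −78 → −45 °C; 4 (1.0 equiv), Et2O, −78 → −25 °C; cannulate into 9 (3 equiv), THF/HMPA (4 equiv), −78 → −20 °C; aq. NH4Cl; excess 9 recovered by distillation
Reagents that add atoms: none
Why: multicomponent dithiane linchpin coupling (Corey–Seebach acyl-anion umpolung with a solvent-gated 1,4-Brook rearrangement), in which 11 opens 4 at CH2, HMPA triggers C→O silyl migration to give carbanion 13, and 13 opens one of the two homotopic oxirane termini of excess 9; no stereocentre is formed or attacked, so C11, C7 and C5 come unchanged from 4 and 9, and only the C11 oxygen is silylated.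

**Step 6**
Reactants: 14 (2R)-1-{2-[(2R)-2-(tert-butyldimethylsilyloxy)undecyl]-1,3-dithian-2-yl}-3-[(2R)-oxiran-2-yl]propan-2-ol; 15 3-(phenylsulfonyl)propanoic acid
Product: 19 (6S)-6-[(2R)-3-{2-[(2R)-2-(tert-butyldimethylsilyloxy)undecyl]-1,3-dithian-2-yl}-2-hydroxypropyl]-5,6-dihydro-2H-pyran-2-one, via sulfonyl dianion 16 (not isolated), via hydroxy acid 17 (not isolated), via sulfonyl lactone 18 (not isolated)
Conditions: 15 (3 equiv), n-BuLi (6 equiv), THF, −78 °C; 14, DMPU, −78 → −20 °C; CF3CO2H (excess), rt; then DBU, 0 °C → rt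
Reagents that add atoms: none
Why: the α-sulfonyl carbanion of dianion 16 (a β-acyl vinyl anion, homoenolate-type d3 equivalent) opens the terminal epoxide at CH2 by SN2, acid closes the δ-hydroxy acid to the six-membered lactone (the C7–OH could only give an eight-membered ring), and DBU expels benzenesulfinate by E1cB to give the conjugated alkene; C5 keeps its configuration because only the neighbouring CH2 is attacked, and the sulfone-bearing centre is destroyed.

**Step 7**
Reactants: 19 (6S)-6-[(2R)-3-{2-[(2R)-2-(tert-butyldimethylsilyloxy)undecyl]-1,3-dithian-2-yl}-2-hydroxypropyl]-5,6-dihydro-2H-pyran-2-one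
Product: 20 (6S)-6-[(2R,6R)-6-(tert-butyldimethylsilyloxy)-2-hydroxy-4-oxopentadecyl]-5,6-dihydro-2H-pyran-2-one
Conditions: PhI(OCOCF3)2 (1.5 equiv), MeCN/H2O 9:1, 0 °C, 10 min; aq. NaHCO3
Reagents that add atoms: water, O
Why: oxidative dithioacetal hydrolysis, in which sulfur is activated by the hypervalent iodine reagent and water unmasks the C9 ketone within minutes under conditions that leave the enoate lactone, the free alcohol and the silyl ether untouched; no stereocentre is involved.

**Step 8**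
Reactants: 20 (6S)-6-[(2R,6R)-6-(tert-butyldimethylsilyloxy)-2-hydroxy-4-oxopentadecyl]-5,6-dihydro-2H-pyran-2-one
Product: 22 (6S)-6-[(2S,4S,6R)-2,4,6-trihydroxypentadecyl]-5,6-dihydro-2H-pyran-2-one, via silyl ether 21 (not isolated)
Conditions: Et2BOMe (1.2 equiv), THF/MeOH 4:1, −78 °C; NaBH4 (1.2 equiv), −78 °C; AcOH, co-evaporate with MeOH; then 48% aq. HF, MeCN, 0 °C → rt
Reagents that add atoms: none
Why: Narasaka–Prasad reduction, in which the C7–O–BEt2 chelate of the β-hydroxy ketone takes external hydride axially on the half-chair to give the 7,9-syn diol (the silylated C11 oxygen cannot chelate, so the new centre is 9,11-anti as required), followed by acidic fluoride desilylation of C11–O.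

**Compound list**
1 | (R)-epichlorohydrin [(2R)-2-(chloromethyl)oxirane] | ClC[C@H]1CO1 | starting material
2 | n-octylmagnesium bromide | CCCCCCCC[Mg]Br | starting material
3 | bromomagnesium (2R)-1-chloroundecan-2-olate | ClC[C@H](O[Mg]Br)CCCCCCCCC | intermediate
4 | (2R)-2-nonyloxirane [(R)-1,2-epoxyundecane] | CCCCCCCCC[C@@H]1CO1 | intermediate
5 | pentane-2,4-dione (acetylacetone) | CC(=O)CC(C)=O | starting material
6 | chloroacetyl chloride | ClCC(Cl)=O | starting material
7 | 1,5-dichloropentane-2,4-dione | ClCC(=O)CC(=O)CCl | intermediate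
8 | (2R,4R)-1,5-dichloropentane-2,4-diol | ClC[C@H](O)C[C@@H](O)CCl | intermediate
9 | (2R,4R)-1,2:4,5-diepoxypentane [(2R,2'R)-2,2'-methylenebis(oxirane)] | C1[C@H](O1)C[C@@H]2CO2 | intermediate
10 | 2-(tert-butyldimethylsilyl)-1,3-dithiane | CC(C)(C)[Si](C)(C)C1SCCCS1 | starting material
11 | 2-lithio-2-(tert-butyldimethylsilyl)-1,3-dithiane | CC(C)(C)[Si](C)(C)C1([Li])SCCCS1 | intermediate
12 | lithium (2R)-1-[2-(tert-butyldimethylsilyl)-1,3-dithian-2-yl]undecan-2-olate | CCCCCCCCC[C@@H](O[Li])CC1(SCCCS1)[Si](C)(C)C(C)(C)C | intermediate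
13 | 2-lithio-2-[(2R)-2-(tert-butyldimethylsilyloxy)undecyl]-1,3-dithiane | CCCCCCCCC[C@@H](O[Si](C)(C)C(C)(C)C)CC1([Li])SCCCS1 | intermediate
14 | (2R)-1-{2-[(2R)-2-(tert-butyldimethylsilyloxy)undecyl]-1,3-dithian-2-yl}-3-[(2R)-oxiran-2-yl]propan-2-ol | CCCCCCCCC[C@@H](O[Si](C)(C)C(C)(C)C)CC1(SCCCS1)C[C@H](O)C[C@@H]2CO2 | intermediate
15 | 3-(phenylsulfonyl)propanoic acid | OC(=O)CCS(=O)(=O)c1ccccc1 | starting material
16 | lithium 3-lithio-3-(phenylsulfonyl)propanoate | [Li]OC(=O)CC([Li])S(=O)(=O)c1ccccc1 | intermediate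
17 | (5R,7R)-8-{2-[(2R)-2-(tert-butyldimethylsilyloxy)undecyl]-1,3-dithian-2-yl}-5,7-dihydroxy-3-(phenylsulfonyl)octanoic acid (both C3 epimers) | CCCCCCCCC[C@@H](O[Si](C)(C)C(C)(C)C)CC1(SCCCS1)C[C@H](O)C[C@@H](O)CC(CC(O)=O)S(=O)(=O)c2ccccc2 | intermediate
18 | (6R)-6-[(2R)-3-{2-[(2R)-2-(tert-butyldimethylsilyloxy)undecyl]-1,3-dithian-2-yl}-2-hydroxypropyl]-4-(phenylsulfonyl)oxan-2-one (both C4 epimers) | CCCCCCCCC[C@@H](O[Si](C)(C)C(C)(C)C)CC1(SCCCS1)C[C@H](O)C[C@@H]2CC(CC(=O)O2)S(=O)(=O)c3ccccc3 | intermediate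
19 | (6S)-6-[(2R)-3-{2-[(2R)-2-(tert-butyldimethylsilyloxy)undecyl]-1,3-dithian-2-yl}-2-hydroxypropyl]-5,6-dihydro-2H-pyran-2-one | CCCCCCCCC[C@@H](O[Si](C)(C)C(C)(C)C)CC1(SCCCS1)C[C@H](O)C[C@@H]2CC=CC(=O)O2 | intermediate
20 | (6S)-6-[(2R,6R)-6-(tert-butyldimethylsilyloxy)-2-hydroxy-4-oxopentadecyl]-5,6-dihydro-2H-pyran-2-one | CCCCCCCCC[C@@H](O[Si](C)(C)C(C)(C)C)CC(=O)C[C@H](O)C[C@@H]1CC=CC(=O)O1 | intermediate
21 | (6S)-6-[(2S,4R,6R)-6-(tert-butyldimethylsilyloxy)-2,4-dihydroxypentadecyl]-5,6-dihydro-2H-pyran-2-one | CCCCCCCCC[C@@H](O[Si](C)(C)C(C)(C)C)C[C@H](O)C[C@H](O)C[C@@H]1CC=CC(=O)O1 | intermediate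
22 | (6S)-6-[(2S,4S,6R)-2,4,6-trihydroxypentadecyl]-5,6-dihydro-2H-pyran-2-one | CCCCCCCCC[C@@H](O)C[C@H](O)C[C@H](O)C[C@@H]1CC=CC(=O)O1 | target

**Totals**
Total step count: 8. Longest linear sequence: 7 (steps 2 to 8, from acetylacetone). Step 1 is a one-step side branch.

**Three steps most likely to fail**

Step 5. Carbanion 13 may open both ends of 9 (statistical bis-adduct), or the Brook shift may be incomplete when the alkoxide is run into the HMPA solution. Fallback: give up the relay and make the two bonds in separate operations. It sets out from 4, which is opened with 1,3-dithiane/n-BuLi (THF, −30 °C) to give (2R)-1-(1,3-dithian-2-yl)undecan-2-ol F1. Silylation (TBSCl, imidazole, DMF) gives tert-butyl{[(2R)-1-(1,3-dithian-2-yl)undecan-2-yl]oxy}dimethylsilane F2. Deprotonation of F2 (t-BuLi, THF/HMPA, −78 °C) gives carbanion 13 directly, which is titrated slowly into 9 (4 equiv) at −78 °C. The route is rejoined at 14.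

Step 6. The sulfonyl dianion may be too sluggish or too short-lived toward the alkoxide-bearing epoxide, or lactonisation in the flask may stall. Fallback: use an alkynoate as the three-carbon reversed-polarity unit and close the ring by hydrogenation after the sulfur has been removed. It sets out from 14, which is opened with ethyl propiolate/n-BuLi/BF3·OEt2 (THF, −78 °C) to give ethyl (5S,7R)-8-{2-[(2R)-2-(tert-butyldimethylsilyloxy)undecyl]-1,3-dithian-2-yl}-5,7-dihydroxyoct-2-ynoate F3. PhI(OCOCF3)2 in aqueous MeCN unmasks ethyl (5S,7R,11R)-11-(tert-butyldimethylsilyloxy)-5,7-dihydroxy-9-oxoicos-2-ynoate F4. Et2BOMe/NaBH4 gives ethyl (5S,7R,9R,11R)-11-(tert-butyldimethylsilyloxy)-5,7,9-trihydroxyicos-2-ynoate F5. Semi-hydrogenation (H2, Pd/CaCO3 poisoned by Pb(OAc)2, quinoline, EtOAc) gives ethyl (2Z,5S,7R,9R,11R)-11-(tert-butyldimethylsilyloxy)-5,7,9-trihydroxyicos-2-enoate F6, which lactonises (PPTS, toluene, 60 °C) to 21. The route is rejoined at 21, which is desilylated with aqueous HF as in step 8.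

Step 8. Hydride may add 1,4 to the enoate lactone, or the one-flask desilylation may be incomplete. Fallback: keep the alkene masked as the β-sulfone until after the reduction. It sets out from 18, obtained by stopping step 6 before DBU and isolating it. PhI(OCOCF3)2 in aqueous MeCN gives (6R)-6-[(2R,6R)-6-(tert-butyldimethylsilyloxy)-2-hydroxy-4-oxopentadecyl]-4-(phenylsulfonyl)oxan-2-one F7. Et2BOMe/NaBH4 (THF/MeOH, −78 °C) gives (6R)-6-[(2S,4R,6R)-6-(tert-butyldimethylsilyloxy)-2,4-dihydroxypentadecyl]-4-(phenylsulfonyl)oxan-2-one F8. DBU (CH2Cl2, 0 °C) eliminates sulfinate to give 21. The route is rejoined at 21, which is desilylated with aqueous HF to 22.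

**Further compounds**
F1 | step 5 | (2R)-1-(1,3-dithian-2-yl)undecan-2-ol | CCCCCCCCC[C@@H](O)CC1SCCCS1
F2 | step 5 | tert-butyl{[(2R)-1-(1,3-dithian-2-yl)undecan-2-yl]oxy}dimethylsilane | CCCCCCCCC[C@@H](O[Si](C)(C)C(C)(C)C)CC1SCCCS1
F3 | step 6 | ethyl (5S,7R)-8-{2-[(2R)-2-(tert-butyldimethylsilyloxy)undecyl]-1,3-dithian-2-yl}-5,7-dihydroxyoct-2-ynoate | CCCCCCCCC[C@@H](O[Si](C)(C)C(C)(C)C)CC1(SCCCS1)C[C@H](O)C[C@@H](O)CC#CC(=O)OCC
F4 | step 6 | ethyl (5S,7R,11R)-11-(tert-butyldimethylsilyloxy)-5,7-dihydroxy-9-oxoicos-2-ynoate | CCCCCCCCC[C@@H](O[Si](C)(C)C(C)(C)C)CC(=O)C[C@H](O)C[C@@H](O)CC#CC(=O)OCC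
F5 | step 6 | ethyl (5S,7R,9R,11R)-11-(tert-butyldimethylsilyloxy)-5,7,9-trihydroxyicos-2-ynoate | CCCCCCCCC[C@@H](O[Si](C)(C)C(C)(C)C)C[C@H](O)C[C@H](O)C[C@@H](O)CC#CC(=O)OCC
F6 | step 6 | ethyl (2Z,5S,7R,9R,11R)-11-(tert-butyldimethylsilyloxy)-5,7,9-trihydroxyicos-2-enoate | CCCCCCCCC[C@@H](O[Si](C)(C)C(C)(C)C)C[C@H](O)C[C@H](O)C[C@@H](O)C/C=C\C(=O)OCC
F7 | step 8 | (6R)-6-[(2R,6R)-6-(tert-butyldimethylsilyloxy)-2-hydroxy-4-oxopentadecyl]-4-(phenylsulfonyl)oxan-2-one | CCCCCCCCC[C@@H](O[Si](C)(C)C(C)(C)C)CC(=O)C[C@H](O)C[C@@H]1CC(CC(=O)O1)S(=O)(=O)c2ccccc2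
F8 | step 8 | (6R)-6-[(2S,4R,6R)-6-(tert-butyldimethylsilyloxy)-2,4-dihydroxypentadecyl]-4-(phenylsulfonyl)oxan-2-one | CCCCCCCCC[C@@H](O[Si](C)(C)C(C)(C)C)C[C@H](O)C[C@H](O)C[C@@H]1CC(CC(=O)O1)S(=O)(=O)c2ccccc2
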